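**Strategy.** The route rests on cutting the bond between C5 of the benzo ring of the 2,3-dihydrobenzofuran and the neighbouring olefinic carbon of the stilbene. A late Mizoroki–Heck reaction joins the enantiopure (2R,3S)-5-bromo-dihydrobenzofuran to 3,5-bis(silyloxy)styrene, forging this aryl–vinyl bond and setting the E double bond in one operation. It exploits the fact that C5 is an sp2 carbon para to O1 and remote from the C2/C3 stereocentres of the furan ring, so these pass through untouched. The bromide arises from a Rh-catalysed enantioselective benzylic C–H insertion of an aryl diazoacetate, followed by C3 epimerisation to the trans series and ester reduction.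

Key step: step 10

**Assumptions.**
- Compounds 1, 4 and 11 are taken as commercially available.
- The sense of induction of Rh2(S-PTTL)4 (dirhodium tetrakis[N-phthaloyl-(S)-tert-leucinate]) is assumed to be the one described for 5-bromo-2-(benzyloxy)phenyl diazoacetates, which corresponds to 2R here. If the extra 3-methoxy group reverses it, the (R)-configured catalyst is used instead.

**Route**

Step 1
Reactants: 1 syringaldehyde (4-hydroxy-3,5-dimethoxybenzaldehyde)
Product: 2 3,5-dimethoxy-4-(triisopropylsilyloxy)benzaldehyde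
Conditions: TIPSCl, imidazole, DMF, rt
Reagents that add atoms: triisopropylsilyl chloride, CC(C)[Si](Cl)(C(C)C)C(C)C
Why: Imidazole-promoted O-silylation of the phenol should give a TIPS ether hindered enough to survive the later basic and reductive steps.

Step 2
Reactants: 2 3,5-dimethoxy-4-(triisopropylsilyloxy)benzaldehyde
Product: 3 [3,5-dimethoxy-4-(triisopropylsilyloxy)phenyl]methanol
Conditions: NaBH4, MeOH, 0 °C
Reagents that add atoms: none
Why: Borohydride reduction of the aldehyde should give the benzylic alcohol without touching the aryl silyl ether.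

Step 3
Reactants: 4 4-bromo-2-methoxyphenol
Product: 5 4-bromo-2-iodo-6-methoxyphenol
Conditions: NaI, NaOH, aq NaOCl, MeOH, 0 °C
Reagents that add atoms: sodium iodide, [Na+].[I-]
Why: Electrophilic aromatic iodination of the phenoxide by hypoiodite formed in situ should occur at the only free ortho position, the para position being blocked by bromine.

Step 4
Reactants: 3 [3,5-dimethoxy-4-(triisopropylsilyloxy)phenyl]methanol; 5 4-bromo-2-iodo-6-methoxyphenol
Product: 6 5-bromo-1-iodo-3-methoxy-2-{[3,5-dimethoxy-4-(triisopropylsilyloxy)phenyl]methoxy}benzene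
Conditions: PPh3, DIAD, THF, 0 °C to rt
Reagents that add atoms: none
Why: Mitsunobu etherification should join the acidic, di-ortho-substituted phenol to the primary benzylic alcohol under neutral conditions that spare the silyl ether.

Step 5
Reactants: 6 5-bromo-1-iodo-3-methoxy-2-{[3,5-dimethoxy-4-(triisopropylsilyloxy)phenyl]methoxy}benzene
Product: 7 ethyl 2-(5-bromo-3-methoxy-2-{[3,5-dimethoxy-4-(triisopropylsilyloxy)phenyl]methoxy}phenyl)-2-diazoacetate
Conditions: ethyl diazoacetate, Pd(PPh3)4 (5 mol%), Ag2CO3 (0.5 equiv), Et3N, toluene, rt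
Reagents that add atoms: ethyl diazoacetate, CCOC(=O)C=[N+]=[N-]
Why: Pd-catalysed cross-coupling of an aryl iodide with the C–H bond of a diazoacetate (diazo group retained) should occur selectively at C–I, since Pd(PPh3)4 does not add to the C–Br bond at room temperature.

Step 6
Reactants: 7 ethyl 2-(5-bromo-3-methoxy-2-{[3,5-dimethoxy-4-(triisopropylsilyloxy)phenyl]methoxy}phenyl)-2-diazoacetate
Product: 9 ethyl (2R,3R)-5-bromo-2-[3,5-dimethoxy-4-(triisopropylsilyloxy)phenyl]-7-methoxy-2,3-dihydro-1-benzofuran-3-carboxylate (trans ester), via cis-(2R,3S) ester 8 (not isolated)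
Conditions: Rh2(S-PTTL)4 (2 mol%), toluene, −60 °C; then NaOEt (0.3 equiv), EtOH, 0 °C to rt
Reagents that add atoms: none
Why: Intramolecular Rh(II)-carbenoid 1,5 C–H insertion into the electron-rich benzylic C–H bond should close the dihydrofuran ring as the cis ester, with the chiral carboxylate catalyst selecting one enantiotopic hydrogen and so setting C2 (R); base epimerisation at C3 (alpha to the ester) should then give the thermodynamically favoured trans ester while C2 stays untouched.

Step 7
Reactants: 9 ethyl (2R,3R)-5-bromo-2-[3,5-dimethoxy-4-(triisopropylsilyloxy)phenyl]-7-methoxy-2,3-dihydro-1-benzofuran-3-carboxylate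
Product: 10 {(2R,3S)-5-bromo-2-[3,5-dimethoxy-4-(triisopropylsilyloxy)phenyl]-7-methoxy-2,3-dihydro-1-benzofuran-3-yl}methanol
Conditions: DIBAL-H, CH2Cl2, −78 to 0 °C; Rochelle salt work-up
Reagents that add atoms: none
Why: Hydride reduction of the ester to the primary alcohol should spare the aryl bromide and the silyl ether and removes the acidic C3–H, fixing the trans relationship before the base- and heat-mediated coupling.

Step 8
Reactants: 11 3,5-dihydroxybenzaldehyde
Product: 12 3,5-bis(tert-butyldimethylsilyloxy)benzaldehyde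
Conditions: TBSCl, imidazole, DMF, rt
Reagents that add atoms: tert-butyldimethylsilyl chloride, CC(C)(C)[Si](C)(C)Cl
Why: Standard imidazole-promoted bis-silylation of the two phenols masks them for the ylide and palladium steps.

Step 9
Reactants: 12 3,5-bis(tert-butyldimethylsilyloxy)benzaldehyde
Product: 13 3,5-bis(tert-butyldimethylsilyloxy)styrene
Conditions: Ph3PCH3Br, n-BuLi, THF, −78 °C to rt
Reagents that add atoms: methyltriphenylphosphonium bromide, C[P+](c1ccccc1)(c1ccccc1)c1ccccc1.[Br-]
Why: Wittig methylenation of the aldehyde with a salt-free-of-alkoxide ylide should give the terminal styrene without cleaving the aryl silyl ethers.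

Step 10
Reactants: 10 {(2R,3S)-5-bromo-2-[3,5-dimethoxy-4-(triisopropylsilyloxy)phenyl]-7-methoxy-2,3-dihydro-1-benzofuran-3-yl}methanol; 13 3,5-bis(tert-butyldimethylsilyloxy)styrene
Product: 14 {(2R,3S)-5-[(E)-2-[3,5-bis(tert-butyldimethylsilyloxy)phenyl]ethenyl]-2-[3,5-dimethoxy-4-(triisopropylsilyloxy)phenyl]-7-methoxy-2,3-dihydro-1-benzofuran-3-yl}methanol
Conditions: Pd2(dba)3 (2.5 mol%), [HP(t-Bu)3]BF4 (10 mol%), Cy2NMe, 1,4-dioxane, 60–80 °C
Reagents that add atoms: none
Why: Mizoroki–Heck reaction: Pd(0)/P(t-Bu)3 should add oxidatively to the C5–Br bond of 10, the aryl–Pd species should insert the terminal olefin carbon of 13 in a syn fashion, and syn-β-hydride elimination should release the stilbene. The closest known reaction type is the Heck arylation of styrenes with electron-rich aryl bromides under bulky trialkylphosphine catalysis. No ring is closed and no stereocentre is formed; the only new stereo-element is the C=C geometry, which should be E because β-hydride elimination proceeds from the rotamer that places the two aryl groups anti. The step needs regioselectivity for the terminal carbon of the styrene, secured by the neutral Pd pathway and the steric bias of the monosubstituted olefin, and chemoselectivity for C–Br, the only carbon–halogen bond in 10. C2 and C3 are not at risk, because no acidic C–H remains after the ester reduction and the silylated syringyl oxygen cannot open the furan ring through a quinone methide. The free primary alcohol and the three aryl silyl ethers should tolerate the hindered amine base in dioxane.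

Step 11
Reactants: 14 {(2R,3S)-5-[(E)-2-[3,5-bis(tert-butyldimethylsilyloxy)phenyl]ethenyl]-2-[3,5-dimethoxy-4-(triisopropylsilyloxy)phenyl]-7-methoxy-2,3-dihydro-1-benzofuran-3-yl}methanol
Product: 15 gnetucleistol F, 5-[(E)-2-[(2R,3S)-2-(4-hydroxy-3,5-dimethoxyphenyl)-3-(hydroxymethyl)-7-methoxy-2,3-dihydro-1-benzofuran-5-yl]ethenyl]benzene-1,3-diol
Conditions: TBAF, AcOH, THF, 0 °C to rt, under argon in the dark
Reagents that add atoms: none
Why: Fluoride-mediated cleavage of all three aryl silyl ethers, buffered with acetic acid so that no free phenoxide can open the furan ring or oxidise, should release the target with stereocentres and olefin geometry unchanged.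

**Compound list**

1 | syringaldehyde (4-hydroxy-3,5-dimethoxybenzaldehyde) | COc1cc(C=O)cc(OC)c1O | starting material
2 | 3,5-dimethoxy-4-(triisopropylsilyloxy)benzaldehyde | COc1cc(C=O)cc(OC)c1O[Si](C(C)C)(C(C)C)C(C)C | intermediate
3 | [3,5-dimethoxy-4-(triisopropylsilyloxy)phenyl]methanol | COc1cc(CO)cc(OC)c1O[Si](C(C)C)(C(C)C)C(C)C | intermediate
4 | 4-bromo-2-methoxyphenol | COc1cc(Br)ccc1O | starting material
5 | 4-bromo-2-iodo-6-methoxyphenol | COc1cc(Br)cc(I)c1O | intermediate
6 | 5-bromo-1-iodo-3-methoxy-2-{[3,5-dimethoxy-4-(triisopropylsilyloxy)phenyl]methoxy}benzene | COc1cc(Br)cc(I)c1OCc1cc(OC)c(O[Si](C(C)C)(C(C)C)C(C)C)c(OC)c1 | intermediate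
7 | ethyl 2-(5-bromo-3-methoxy-2-{[3,5-dimethoxy-4-(triisopropylsilyloxy)phenyl]methoxy}phenyl)-2-diazoacetate | CCOC(=O)C(=[N+]=[N-])c1cc(Br)cc(OC)c1OCc1cc(OC)c(O[Si](C(C)C)(C(C)C)C(C)C)c(OC)c1 | intermediate
8 | ethyl (2R,3S)-5-bromo-2-[3,5-dimethoxy-4-(triisopropylsilyloxy)phenyl]-7-methoxy-2,3-dihydro-1-benzofuran-3-carboxylate (cis ester, formed in the flask) | COc1cc([C@@H]2Oc3c(OC)cc(Br)cc3[C@@H]2C(=O)OCC)cc(OC)c1O[Si](C(C)C)(C(C)C)C(C)C | intermediate
9 | ethyl (2R,3R)-5-bromo-2-[3,5-dimethoxy-4-(triisopropylsilyloxy)phenyl]-7-methoxy-2,3-dihydro-1-benzofuran-3-carboxylate (trans ester) | COc1cc([C@@H]2Oc3c(OC)cc(Br)cc3[C@H]2C(=O)OCC)cc(OC)c1O[Si](C(C)C)(C(C)C)C(C)C | intermediate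
10 | {(2R,3S)-5-bromo-2-[3,5-dimethoxy-4-(triisopropylsilyloxy)phenyl]-7-methoxy-2,3-dihydro-1-benzofuran-3-yl}methanol | COc1cc([C@@H]2Oc3c(OC)cc(Br)cc3[C@H]2CO)cc(OC)c1O[Si](C(C)C)(C(C)C)C(C)C | intermediate
11 | 3,5-dihydroxybenzaldehyde | O=Cc1cc(O)cc(O)c1 | starting material
12 | 3,5-bis(tert-butyldimethylsilyloxy)benzaldehyde | O=Cc1cc(O[Si](C)(C)C(C)(C)C)cc(O[Si](C)(C)C(C)(C)C)c1 | intermediate
13 | 3,5-bis(tert-butyldimethylsilyloxy)styrene | C=Cc1cc(O[Si](C)(C)C(C)(C)C)cc(O[Si](C)(C)C(C)(C)C)c1 | intermediate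
14 | {(2R,3S)-5-[(E)-2-[3,5-bis(tert-butyldimethylsilyloxy)phenyl]ethenyl]-2-[3,5-dimethoxy-4-(triisopropylsilyloxy)phenyl]-7-methoxy-2,3-dihydro-1-benzofuran-3-yl}methanol | COc1cc([C@@H]2Oc3c(OC)cc(/C=C/c4cc(O[Si](C)(C)C(C)(C)C)cc(O[Si](C)(C)C(C)(C)C)c4)cc3[C@H]2CO)cc(OC)c1O[Si](C(C)C)(C(C)C)C(C)C | intermediate
15 | gnetucleistol F | COc1cc([C@@H]2Oc3c(OC)cc(/C=C/c4cc(O)cc(O)c4)cc3[C@H]2CO)cc(OC)c1O | target

**Step count.** Total: 11 steps. Longest linear sequence: 8 steps (1, 2, 4, 5, 6, 7, 10, 11).

**Steps most likely to fail, each with a fallback**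

Step 6. The catalyst may discriminate the two enantiotopic benzylic hydrogens poorly because the extra methoxy group beside the benzyloxy oxygen twists the ether. Enantiopurity may also erode during the epimerisation through reversible retro-oxa-Michael opening of the furan ring. The fallback gives up catalyst control for a classical resolution; it sets out from 7 and comes back at 10. Compound 7 is decomposed with achiral Rh2(OAc)4 in CH2Cl2 to the racemic cis ester F1, which is epimerised in the same flask with NaOEt to the racemic trans ester F2. DIBAL-H reduction gives the racemic trans alcohol F3. Acylation with (1S)-(−)-camphanic chloride (O=C(Cl)[C@@]12CC[C@@](C)(C(=O)O1)C2(C)C; Et3N, DMAP, CH2Cl2) gives the (2R,3S)-alcohol camphanate F4 and its diastereomer, the (2S,3R)-alcohol camphanate F5. These are separated by chromatography or crystallisation, and methanolysis of F4 (K2CO3, MeOH) returns 10.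

Step 5. Oxidative addition next to the bulky ortho-benzyloxy group may be slow, so that the diazoacetate decomposes or dimerises before it couples, or palladium begins to add to the C–Br bond. The fallback builds the diazo group by a Bamford–Stevens sequence; it sets out from 6 and comes back at 7. Iodine–magnesium exchange of 6 with i-PrMgCl·LiCl (THF, −40 °C; selective for iodine over bromine) and trapping with diethyl oxalate gives the aryl glyoxylate F6. Condensation with tosylhydrazide gives the tosylhydrazone F7, and DBU in CH2Cl2 eliminates sulfinate to give 7.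

Step 10. The electron-rich bromide may add to palladium slowly, so that at the temperature required the aryl silyl ethers are lost or the styrene oligomerises, and some arylation at the internal olefin carbon may occur. The fallback forms the same aryl–vinyl bond by Suzuki–Miyaura coupling; it sets out from 13 (with 10) and comes back at 14. Cross-metathesis of 13 with vinylboronic acid pinacol ester (second-generation Grubbs catalyst, CH2Cl2, 40 °C) gives the (E)-styrylboronate F8. Coupling of F8 with 10 (Pd(dppf)Cl2, K3PO4, dioxane/H2O, 70 °C) transfers the preformed E-alkene with retention and gives 14. Any partial desilylation is harmless because step 11 removes all silyl groups.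

**Further compounds**

F1 | step 6 | racemic cis ethyl 5-bromo-2-[3,5-dimethoxy-4-(triisopropylsilyloxy)phenyl]-7-methoxy-2,3-dihydro-1-benzofuran-3-carboxylate (both enantiomers) | COc1cc([C@@H]2Oc3c(OC)cc(Br)cc3[C@@H]2C(=O)OCC)cc(OC)c1O[Si](C(C)C)(C(C)C)C(C)C.COc1cc([C@H]2Oc3c(OC)cc(Br)cc3[C@H]2C(=O)OCC)cc(OC)c1O[Si](C(C)C)(C(C)C)C(C)C
F2 | step 6 | racemic trans ethyl 5-bromo-2-[3,5-dimethoxy-4-(triisopropylsilyloxy)phenyl]-7-methoxy-2,3-dihydro-1-benzofuran-3-carboxylate (both enantiomers) | COc1cc([C@@H]2Oc3c(OC)cc(Br)cc3[C@H]2C(=O)OCC)cc(OC)c1O[Si](C(C)C)(C(C)C)C(C)C.COc1cc([C@H]2Oc3c(OC)cc(Br)cc3[C@@H]2C(=O)OCC)cc(OC)c1O[Si](C(C)C)(C(C)C)C(C)C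
F3 | step 6 | racemic trans {5-bromo-2-[3,5-dimethoxy-4-(triisopropylsilyloxy)phenyl]-7-methoxy-2,3-dihydro-1-benzofuran-3-yl}methanol (both enantiomers) | COc1cc([C@@H]2Oc3c(OC)cc(Br)cc3[C@H]2CO)cc(OC)c1O[Si](C(C)C)(C(C)C)C(C)C.COc1cc([C@H]2Oc3c(OC)cc(Br)cc3[C@@H]2CO)cc(OC)c1O[Si](C(C)C)(C(C)C)C(C)C
F4 | step 6 | (1S,4R)-camphanate of the (2R,3S) alcohol | COc1cc([C@@H]2Oc3c(OC)cc(Br)cc3[C@H]2COC(=O)[C@@]23CC[C@@](C)(C(=O)O2)C3(C)C)cc(OC)c1O[Si](C(C)C)(C(C)C)C(C)C
F5 | step 6 | (1S,4R)-camphanate of the (2S,3R) alcohol | COc1cc([C@H]2Oc3c(OC)cc(Br)cc3[C@@H]2COC(=O)[C@@]23CC[C@@](C)(C(=O)O2)C3(C)C)cc(OC)c1O[Si](C(C)C)(C(C)C)C(C)C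
F6 | step 5 | ethyl 2-(5-bromo-3-methoxy-2-{[3,5-dimethoxy-4-(triisopropylsilyloxy)phenyl]methoxy}phenyl)-2-oxoacetate | CCOC(=O)C(=O)c1cc(Br)cc(OC)c1OCc1cc(OC)c(O[Si](C(C)C)(C(C)C)C(C)C)c(OC)c1
F7 | step 5 | tosylhydrazone of F6 | CCOC(=O)C(=NNS(=O)(=O)c1ccc(C)cc1)c1cc(Br)cc(OC)c1OCc1cc(OC)c(O[Si](C(C)C)(C(C)C)C(C)C)c(OC)c1
F8 | step 10 | (E)-2-[3,5-bis(tert-butyldimethylsilyloxy)phenyl]ethenylboronic acid pinacol ester | CC1(C)OB(/C=C/c2cc(O[Si](C)(C)C(C)(C)C)cc(O[Si](C)(C)C(C)(C)C)c2)OC1(C)C
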